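**Strategy**

Everything rests on cutting the C3–C4 bond of the tetrahydrofuran ring (O1, C2, C3, C4, C5). In the target C3 bears CH2OH and C4 bears a veratrylmethyl group, the exact pattern left when trivalent titanium opens a terminal epoxide to a C3 radical that adds 5-exo to the styrene bond of an O-cinnamyl group carried by the C2 benzylic oxygen. That single operation closes the only new ring, forms C3–C4, sets C3 and C4 from C2 and liberates the primary alcohol. The precursor is an enantioenriched aryl oxiranyl carbinol, obtained by Sharpless kinetic resolution, etherified with 3,4-dimethoxycinnamyl bromide.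

Key step: step 7

Remark: the ring is numbered O1, C2, C3, C4, C5, with C9 for the hydroxymethyl carbon on C3. The sense of the kinetic resolution is taken from the empirical Sharpless face rule, with the aryl group in the place of the carbinol substituent. The configuration and enantiomeric purity of 5 would be checked by Mosher ester analysis and chiral HPLC before material is committed, and L-(+)-tartrate would be substituted if the opposite sense were found.

**Route**

Step 1
Reactants: 1 vanillin
Product: 2 3-methoxy-4-(triisopropylsilyloxy)benzaldehyde
Conditions: i-Pr3SiCl, imidazole, DMF, rt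
Reagents that add atoms: triisopropylsilyl chloride, CC(C)[Si](Cl)(C(C)C)C(C)C
Why: Imidazole-promoted silylation of the phenol leaves the aldehyde untouched and gives a bulky aryl silyl ether that should tolerate the organomagnesium, hydride base, titanium alkoxide and radical conditions ahead and can be removed at the end with fluoride, with no hydrogenolysis and no acid at the benzylic ether.

Step 2
Reactants: 2 3-methoxy-4-(triisopropylsilyloxy)benzaldehyde; 3 vinylmagnesium bromide
Product: 4 racemic 1-[3-methoxy-4-(triisopropylsilyloxy)phenyl]prop-2-en-1-ol
Conditions: THF, −78 → 0 °C; then sat. aq NH4Cl; used without delay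
Reagents that add atoms: none
Why: Grignard 1,2-addition to an aromatic aldehyde forms the C2–C3 bond, with no stereocontrol needed because the racemate is resolved next, and the neutral quench spares the acid-labile electron-rich benzylic allylic carbinol.

Step 3
Reactants: 4 racemic 1-[3-methoxy-4-(triisopropylsilyloxy)phenyl]prop-2-en-1-ol
Product: 5 (R)-[3-methoxy-4-(triisopropylsilyloxy)phenyl][(S)-oxiran-2-yl]methanol (erythro)
Conditions: Ti(OiPr)4 (0.2 equiv), D-(−)-diisopropyl tartrate (0.24 equiv), anhydrous t-BuOOH (0.45 equiv), 4 Å MS, CH2Cl2, −20 °C; non-basic work-up, chromatography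
Reagents that add atoms: tert-butyl hydroperoxide, CC(C)(C)OO
Why: In this Sharpless kinetic resolution the D-tartrate titanium catalyst epoxidises the (S)-carbinol much faster than its mirror image and on the face that gives the erythro epoxy alcohol, so limiting the oxidant to under half an equivalent converts only that enantiomer (at most half of 4) and fixes the C2 configuration by reagent control, while the oxirane centre formed alongside is only a relay that is erased in step 7.

Step 4
Reactants: 6 (E)-3,4-dimethoxycinnamic acid
Product: 8 (E)-3,4-dimethoxycinnamyl alcohol, via ethyl carbonic mixed anhydride 7 (not isolated)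
Conditions: ClCO2Et, Et3N, THF, −10 °C; then NaBH4, THF–H2O, 0 °C → rt
Reagents that add atoms: none
Why: Activation of the acid as its mixed carbonic anhydride followed by borohydride reduction delivers hydride 1,2 to the acyl carbon only, so the conjugated E double bond should be kept and an ester isolation is saved.

Step 5
Reactants: 8 (E)-3,4-dimethoxycinnamyl alcohol
Product: 9 (E)-3,4-dimethoxycinnamyl bromide
Conditions: PBr3 (0.4 equiv), Et2O, 0 °C; used crude and cold at once
Reagents that add atoms: phosphorus tribromide, BrP(Br)Br
Why: Bromination of a primary allylic alcohol through its phosphite ester proceeds by bromide displacement at the primary carbon with the conjugated E geometry retained, and immediate use avoids ionisation of this electron-rich allylic halide.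

Step 6
Reactants: 5 (R)-[3-methoxy-4-(triisopropylsilyloxy)phenyl][(S)-oxiran-2-yl]methanol; 9 (E)-3,4-dimethoxycinnamyl bromide
Product: 10 (S)-2-{(R)-[(E)-3-(3,4-dimethoxyphenyl)prop-2-enyloxy][3-methoxy-4-(triisopropylsilyloxy)phenyl]methyl}oxirane
Conditions: NaH (1.1 equiv), THF, 0 °C; then 9 (1.2 equiv), Bu4NI (cat.), 0 °C → rt
Reagents that add atoms: none
Why: Williamson etherification of the sodium alkoxide with a highly reactive primary allylic bromide under iodide catalysis should be faster in cold, strictly aprotic THF than Payne migration of the oxirane, and leaving out DMF protects the aryl silyl ether; C2 keeps its configuration because only the O–H bond is exchanged.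

Step 7
Reactants: 10 (S)-2-{(R)-[(E)-3-(3,4-dimethoxyphenyl)prop-2-enyloxy][3-methoxy-4-(triisopropylsilyloxy)phenyl]methyl}oxirane
Product: 12 TIPS ether of 4'-O-methyllariciresinol, via cyclised bis-titanium adduct 11 (not isolated)
Conditions: Cp2TiCl2 (2.5 equiv), Zn dust, THF, rt (green Cp2TiCl), added dropwise to 10 in THF (0.02 M), rt, Ar; then cold degassed 1 M HCl, no oxidant
Reagents that add atoms: none
Why: Cp2TiCl, a mild one-electron donor of trivalent titanium, binds the oxirane oxygen and cleaves the internal C–O bond homolytically to the secondary C3 radical with C9 held as a titanium alkoxide; this radical adds to the cinnamyl double bond to form C3–C4, and the veratryl-stabilised benzylic radical is taken up by a second Cp2TiCl and protonated on work-up to the C4 benzyl CH2. The closest known reaction type is the Nugent–RajanBabu titanocene-mediated reductive epoxide opening with radical cyclisation, which is established for epoxy allyl and cinnamyl ethers leading to 3-hydroxymethyl-4-substituted tetrahydrofurans. The tetrahydrofuran, the only ring formed, is closed 5-exo-trig at C3–C4. C3 and C4 are both set under control of the C2 stereocentre through a chair-like Beckwith–Houk transition state in which the C2 aryl group lies pseudo-equatorial, the CH2OTi group on the radical carbon turns trans to it (2,3-trans) and the styrene arm takes the usual 1,5-cis arrangement with CH2OTi (3,4-cis); the oxirane configuration plays no part because that carbon becomes planar. The step needs regioselective opening (secured by the greater stability of the secondary over the primary radical), ring closure faster than reduction of the C3 radical and the β-elimination that would follow (secured by the activated styrene acceptor and by slow addition, which keeps trivalent titanium dilute), and diastereoselection (secured by the C2 aryl group). The near-neutral medium should leave the electron-rich benzylic C2–O bond and the aryl silyl ether intact, and the primary alcohol is delivered directly, with no redox adjustment afterwards.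

Step 8
Reactants: 12 TIPS ether of 4'-O-methyllariciresinol
Product: 13 4'-O-methyllariciresinol
Conditions: Bu4NF (1.1 equiv), AcOH (1.1 equiv), THF, 0 °C
Reagents that add atoms: none
Why: Fluoride-driven desilylation of the aryl silyl ether relies on the strong Si–F bond, and the acetic acid buffer keeps the liberated phenol protonated so that no phenoxide can open the benzylic C2–O1 bond through a quinone methide; all three stereocentres are untouched.

**Compound list**

1 | vanillin (4-hydroxy-3-methoxybenzaldehyde) | COc1cc(C=O)ccc1O | starting material
2 | 3-methoxy-4-(triisopropylsilyloxy)benzaldehyde | COc1cc(C=O)ccc1O[Si](C(C)C)(C(C)C)C(C)C | intermediate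
3 | vinylmagnesium bromide | C=C[Mg]Br | starting material
4 | racemic 1-[3-methoxy-4-(triisopropylsilyloxy)phenyl]prop-2-en-1-ol | COc1cc(C(O)C=C)ccc1O[Si](C(C)C)(C(C)C)C(C)C | intermediate
5 | (R)-[3-methoxy-4-(triisopropylsilyloxy)phenyl][(S)-oxiran-2-yl]methanol | COc1cc([C@H]([C@@H]2CO2)O)ccc1O[Si](C(C)C)(C(C)C)C(C)C | intermediate
6 | (E)-3,4-dimethoxycinnamic acid | COc1ccc(/C=C/C(=O)O)cc1OC | starting material
7 | (E)-3,4-dimethoxycinnamic ethyl carbonic anhydride | COc1ccc(/C=C/C(=O)OC(=O)OCC)cc1OC | intermediate
8 | (E)-3,4-dimethoxycinnamyl alcohol | COc1ccc(/C=C/CO)cc1OC | intermediate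
9 | (E)-3,4-dimethoxycinnamyl bromide | COc1ccc(/C=C/CBr)cc1OC | intermediate
10 | (S)-2-{(R)-[(E)-3-(3,4-dimethoxyphenyl)prop-2-enyloxy][3-methoxy-4-(triisopropylsilyloxy)phenyl]methyl}oxirane | COc1cc([C@H]([C@@H]2CO2)OC/C=C/c2ccc(OC)c(OC)c2)ccc1O[Si](C(C)C)(C(C)C)C(C)C | intermediate
11 | cyclised adduct before work-up: (2S,3R,4R)-tetrahydrofuran with C9–O–TiClCp2 and benzylic C–TiClCp2 (tetravalent titanium; benzylic centre undefined) | COc1cc([C@H]2OC[C@H](C([Ti](Cl)(C3C=CC=C3)C3C=CC=C3)c3ccc(OC)c(OC)c3)[C@@H]2CO[Ti](Cl)(C2C=CC=C2)C2C=CC=C2)ccc1O[Si](C(C)C)(C(C)C)C(C)C | intermediate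
12 | {(2S,3R,4R)-4-(3,4-dimethoxybenzyl)-2-[3-methoxy-4-(triisopropylsilyloxy)phenyl]tetrahydrofuran-3-yl}methanol | COc1cc([C@H]2OC[C@H](Cc3ccc(OC)c(OC)c3)[C@@H]2CO)ccc1O[Si](C(C)C)(C(C)C)C(C)C | intermediate
13 | 4'-O-methyllariciresinol, 4-[(2S,3R,4R)-4-(3,4-dimethoxybenzyl)-3-(hydroxymethyl)tetrahydrofuran-2-yl]-2-methoxyphenol | COc1cc([C@H]2OC[C@H](Cc3ccc(OC)c(OC)c3)[C@@H]2CO)ccc1O | target

**Count and risks**

Total step count: 8. Longest linear sequence: 6 steps (steps 1, 2, 3, 6, 7, 8 from vanillin); the cinnamyl bromide is made in 2 steps (4, 5) and joins at step 6.

Step 7. The ring closure may discriminate the two faces of the styrene incompletely, so that the C4 epimer forms alongside, or the C3 radical may be reduced before it cyclises and the epoxide is then simply deoxygenated. The fallback sets out from 5 and comes back at 12, and it separates the making of C3 from that of C4. 4-Iodo-1,2-dimethoxybenzene and propargyl alcohol would be joined by Sonogashira coupling (Pd(PPh3)2Cl2, CuI, Et3N) to 3-(3,4-dimethoxyphenyl)prop-2-yn-1-ol F1, which PBr3 should convert into 3-(3,4-dimethoxyphenyl)prop-2-ynyl bromide F2. Alkylation of 5 with it under the conditions of step 6 would give the epoxy propargyl ether F3. Cp2TiCl should then close the ring 5-exo-dig onto the alkyne, a fast and irreversible radical trap, to the 4-benzylidene tetrahydrofuran F4, in which only C3 is set in the radical event (trans to the C2 aryl group). C4 would be set afterwards by heterogeneous hydrogenation (H2, Rh on Al2O3, EtOAc), with hydrogen expected on the face away from the neighbouring CH2OH group so that the benzyl group ends cis to it, which gives 12.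

Step 3. Enantiomeric purity may be eroded because, when the resolution is read on the product side, any epoxidation of the slow enantiomer contaminates the product directly; the epoxy alcohol may also be opened on long contact with the titanium alkoxide. The fallback sets out from 4 and comes back at 5, and it resolves on the substrate side instead. The resolution would be run in the opposite sense with Ti(OiPr)4, L-(+)-diisopropyl tartrate and about 0.6 equiv of t-BuOOH, past half conversion, so that the unwanted carbinol is consumed and the unreacted (S)-1-[3-methoxy-4-(triisopropylsilyloxy)phenyl]prop-2-en-1-ol F5 is recovered; its purity rises with conversion. A separate, matched and therefore fast epoxidation of F5 with Ti(OiPr)4, D-(−)-diisopropyl tartrate and t-BuOOH would then give 5 with a second enrichment.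

Step 6. The oxirane may migrate by Payne rearrangement under the alkoxide conditions, or the bromide may be lost by ionisation or attack at its benzylic terminus before it is alkylated. The fallback sets out from 5 and 8 and comes back at 10, and it avoids both the free sodium alkoxide and the bromide. Alcohol 8 would be acetylated (Ac2O, Et3N, DMAP) to (E)-3,4-dimethoxycinnamyl acetate F6. The zinc alkoxide of 5 (Et2Zn, 0.5 equiv) would then be allylated under palladium catalysis (Pd(OAc)2, 2-(di-tert-butylphosphino)biphenyl, THF, rt). The π-allyl complex of divalent palladium should be attacked by the weakly basic zinc alkoxide at its unsubstituted terminus, giving the linear E ether 10.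

**Further compounds**

F1 | step 7 | 3-(3,4-dimethoxyphenyl)prop-2-yn-1-ol | COc1ccc(C#CCO)cc1OC
F2 | step 7 | 3-(3,4-dimethoxyphenyl)prop-2-ynyl bromide | COc1ccc(C#CCBr)cc1OC
F3 | step 7 | (S)-2-{(R)-[3-(3,4-dimethoxyphenyl)prop-2-ynyloxy][3-methoxy-4-(triisopropylsilyloxy)phenyl]methyl}oxirane | COc1cc([C@H]([C@@H]2CO2)OCC#Cc2ccc(OC)c(OC)c2)ccc1O[Si](C(C)C)(C(C)C)C(C)C
F4 | step 7 | {(2S,3R)-4-(3,4-dimethoxybenzylidene)-2-[3-methoxy-4-(triisopropylsilyloxy)phenyl]tetrahydrofuran-3-yl}methanol (alkene geometry not defined) | COc1cc([C@H]2OCC(=Cc3ccc(OC)c(OC)c3)[C@@H]2CO)ccc1O[Si](C(C)C)(C(C)C)C(C)C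
F5 | step 3 | (S)-1-[3-methoxy-4-(triisopropylsilyloxy)phenyl]prop-2-en-1-ol | COc1cc([C@H](C=C)O)ccc1O[Si](C(C)C)(C(C)C)C(C)C
F6 | step 6 | (E)-3,4-dimethoxycinnamyl acetate | COc1ccc(/C=C/COC(C)=O)cc1OC
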